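**Strategy**

Everything rests on reading C3 of the lactone ring (O1, C2, C3, C4, C5) as the terminus of a 1,2-benzyl shift: it bears hydroxyl, the ArCH2 group and the C2 carbonyl. Disconnecting C3–CH2Ar and O1–C2 together leads to an open γ-hydroxy 1,2-diketone whose five-membered hemiketal rearranges (α-ketol/benzilic ester type). One operation closes the lactone, forms the C3–benzyl bond and sets C3 under control of C4. The precursor 17 is a 1,5-diarylpentane-2,3-dione carrying a free hydroxymethyl group (C5) on the stereocentre C4 and the C7 carbinol masked as a TBS ether. Its C4/C7 pair comes from an Evans syn aldol and its dione from an internal alkyne.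

Key step: step 12

Remarks on the chemistry:
- Lactone numbering (O1, C2 carbonyl, C3, C4, C5; C7 = aryl carbinol/ketone carbon) is used for all intermediates. Ar = 4-(benzyloxy)-3-methoxyphenyl; TBS = tert-butyldimethylsilyl.
- The C5 oxygen is carried as a primary TBS ether, not as a benzyl-type ether cleaved by a quinone oxidant. Such an oxidant would also attack the electron-rich benzylic C7 silyl ether and the ArCH2 positions.
- The auxiliary is removed as the Weinreb amide, so C4 never carries CH2OH beside CH2OSi, where silyl migration would invert C4.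
- The C7 configuration (R) is temporary and is erased in step 14.
- Assumption: 4-(benzyloxy)-3-methoxybenzyl alcohol 13 is purchased.

Step 1
Reactants: 1 methyl 3-hydroxypropanoate
Product: 2 methyl 3-[(tert-butyldimethylsilyl)oxy]propanoate
Conditions: TBSCl, imidazole, DMF, 0 °C → rt
Reagents that add atoms: tert-butyldimethylsilyl chloride, CC(C)(C)[Si](C)(C)Cl
Why: Imidazole-promoted silylation of a primary alcohol (silyl ether formation) is routine and installs a C5–O protecting group that fluoride can later remove without oxidant or base.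

Step 2
Reactants: 2 methyl 3-[(tert-butyldimethylsilyl)oxy]propanoate
Product: 3 3-[(tert-butyldimethylsilyl)oxy]propanoic acid
Conditions: LiOH·H2O, THF/H2O, 0 °C → rt; then 1 M HCl to pH 4, 0 °C
Reagents that add atoms: lithium hydroxide, [Li+].[OH-]
Why: Saponification of the methyl ester (acyl substitution by hydroxide) should outpace β-elimination, and a primary TBS ether tolerates aqueous hydroxide and a brief, cold, mildly acidic work-up.

Step 3
Reactants: 3 3-[(tert-butyldimethylsilyl)oxy]propanoic acid; 4 (R)-4-benzyl-2-oxazolidinone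
Product: 6 (R)-4-benzyl-3-{3-[(tert-butyldimethylsilyl)oxy]propanoyl}oxazolidin-2-one, via mixed pivalic anhydride 5 (not isolated)
Conditions: PivCl, Et3N, THF, −20 °C; then LiCl, 4, −20 °C → rt
Reagents that add atoms: none
Why: N-Acylation of the oxazolidinone through a mixed pivalic anhydride (LiCl/Et3N activation) is the standard entry to such imides, attack occurring at the unhindered acyl carbon of 5.

Step 4
Reactants: 6 (R)-4-benzyl-3-{3-[(tert-butyldimethylsilyl)oxy]propanoyl}oxazolidin-2-one; 7 O-benzylvanillin (4-benzyloxy-3-methoxybenzaldehyde)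
Product: 8 (R)-4-benzyl-3-[(2R,3R)-3-Ar-2-(TBSOCH2)-3-hydroxypropanoyl]oxazolidin-2-one
Conditions: Bu2BOTf, i-Pr2NEt, CH2Cl2, 0 °C; then 7, −78 → 0 °C; then pH 7 buffer, MeOH, 30% H2O2, 0 °C
Reagents that add atoms: none
Why: Evans syn aldol, in which the (Z)-boron enolate of 6 reacts through a closed Zimmerman–Traxler chair on the enolate face away from the auxiliary benzyl group, should set C4 (2R) and C7 (3R) as the syn pair, and a boron enolate does not expel the β-silyloxy group.

Step 5
Reactants: 8 (R)-4-benzyl-3-[(2R,3R)-3-Ar-2-(TBSOCH2)-3-hydroxypropanoyl]oxazolidin-2-one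
Product: 9 (2R,3R)-3-Ar-2-(TBSOCH2)-3-hydroxy-N-methoxy-N-methylpropanamide
Conditions: MeNH(OMe)·HCl, AlMe3, CH2Cl2, −20 → 0 °C
Reagents that add atoms: N,O-dimethylhydroxylamine hydrochloride, CNOC.Cl
Why: Weinreb transamination of the imide by the aluminium amide, assisted by the free β-hydroxyl, should cleave the auxiliary without epimerising C4 and gives an acyl group that can be reduced only to the aldehyde stage.

Step 6
Reactants: 9 (2R,3R)-3-Ar-2-(TBSOCH2)-3-hydroxy-N-methoxy-N-methylpropanamide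
Product: 10 (2R,3R)-3-Ar-3-(TBSO)-2-(TBSOCH2)-N-methoxy-N-methylpropanamide
Conditions: TBSOTf, 2,6-lutidine, CH2Cl2, −78 → 0 °C
Reagents that add atoms: tert-butyldimethylsilyl trifluoromethanesulfonate, CC(C)(C)[Si](C)(C)OS(=O)(=O)C(F)(F)F
Why: Silyl triflate/lutidine silylation should cap the hindered benzylic C7 hydroxyl without retro-aldol cleavage and gives the ether that must survive until after the key step.

Step 7
Reactants: 10 (2R,3R)-3-Ar-3-(TBSO)-2-(TBSOCH2)-N-methoxy-N-methylpropanamide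
Product: 12 (3R,4R)-4-Ar-4-(TBSO)-3-(TBSOCH2)but-1-yne, via aldehyde 11 (not isolated)
Conditions: i-Bu2AlH, CH2Cl2, −78 °C; then MeOH, K2CO3, dimethyl (1-diazo-2-oxopropyl)phosphonate, −78 °C → rt
Reagents that add atoms: dimethyl (1-diazo-2-oxopropyl)phosphonate, COP(=O)(OC)C(=[N+]=[N-])C(C)=O
Why: Hydride reduction of the Weinreb amide stops at the chelated aluminium hemiaminal, and the aldehyde released on adding methanol is trapped in the same flask by Ohira–Bestmann (Seyferth–Gilbert) homologation, so the epimerisable C4 centre meets carbonate only briefly.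

Step 8
Reactants: 13 4-(benzyloxy)-3-methoxybenzyl alcohol
Product: 14 4-(benzyloxy)-3-methoxybenzyl chloride
Conditions: SOCl2, CH2Cl2, 0 °C
Reagents that add atoms: thionyl chloride, O=S(Cl)Cl
Why: Chlorodehydroxylation of an electron-rich benzylic alcohol via its chlorosulfite is fast at 0 °C and leaves the aryl benzyl ether intact.

Step 9
Reactants: 12 (3R,4R)-4-Ar-4-(TBSO)-3-(TBSOCH2)but-1-yne; 14 4-(benzyloxy)-3-methoxybenzyl chloride
Product: 15 (4R,5R)-1,5-bis(Ar)-5-(TBSO)-4-(TBSOCH2)pent-2-yne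
Conditions: PdCl2(MeCN)2 (3 mol%), XPhos (9 mol%), Cs2CO3, THF, 65 °C
Reagents that add atoms: none
Why: Copper-free Sonogashira-type coupling of a terminal alkyne with a benzyl chloride (oxidative addition of the benzylic C–Cl bond to zerovalent palladium, carbonate-assisted alkynyl transfer, reductive elimination) forms the C(sp)–C(sp3) bond under a base too weak to deprotonate C4–H, and the electron-rich aryl group disfavours isomerisation to the allene.

Step 10
Reactants: 15 (4R,5R)-1,5-bis(Ar)-5-(TBSO)-4-(TBSOCH2)pent-2-yne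
Product: 16 (4R,5R)-1,5-bis(Ar)-5-(TBSO)-4-(TBSOCH2)pentane-2,3-dione
Conditions: KMnO4, NaHCO3, MgSO4, acetone/H2O, 0 °C → rt
Reagents that add atoms: potassium permanganate, [K+].[O-][Mn](=O)(=O)=O
Why: Buffered permanganate oxidation of an internal alkyne to the 1,2-diketone (via a cyclic manganate ester) runs near neutral pH, where silyl ethers, aryl benzyl ethers and alkoxyarenes are tolerated and C4 is not enolised.

Step 11
Reactants: 16 (4R,5R)-1,5-bis(Ar)-5-(TBSO)-4-(TBSOCH2)pentane-2,3-dione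
Product: 17 (4R,5R)-1,5-bis(Ar)-5-(TBSO)-4-(hydroxymethyl)pentane-2,3-dione
Conditions: HF·pyridine, pyridine, THF, 0 °C
Reagents that add atoms: none
Why: Fluoride-mediated desilylation is much faster for the unhindered primary C5 ether than for the hindered secondary benzylic C7 ether, and the weakly acidic medium neither enolises C4 nor allows silyl migration; 17 is expected in equilibrium with its cyclic hemiketal.

Step 12
Reactants: 17 (4R,5R)-1,5-bis(Ar)-5-(TBSO)-4-(hydroxymethyl)pentane-2,3-dione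
Product: 19 (3S,4R)-3-(ArCH2)-4-[(R)-Ar(TBSO)methyl]-3-hydroxydihydrofuran-2(3H)-one, via cyclic hemiketal 18 (not isolated)
Conditions: Cu(OTf)2 (10 mol%), 2,2′-bipyridine (12 mol%), 4 Å molecular sieves, CH2Cl2, 0 °C → rt
Reagents that add atoms: none
Why: The C5 hydroxyl adds reversibly to the distal C2 ketone, the only carbonyl it can reach without forming a four-membered ring, in a 5-exo-trig closure to hemiketal 18; two-point binding of the hemiketal hydroxyl and the C3 ketone to divalent copper acidifies O–H, polarises C3=O and lets the C2–benzyl bond shift suprafacially to C3 while O1 and the hydroxyl oxygen turn C2 into the lactone carbonyl. The closest known reactions are the Lewis-acid-catalysed α-ketol (acyloin) rearrangement and the benzilic ester rearrangement of 1,2-diketones with an internal alkoxide. The new C3 stereocentre is controlled by C4: the hemiketal epimers interconvert through 17 (Curtin–Hammett), and the epimer carrying benzyl on the ring face opposite the bulky C4 side chain should migrate faster, placing benzyl trans and hydroxyl cis to that chain (3S). Benzyl migrates and not O1, because the endocyclic C2–O1 bond lies in the carbonyl plane and cannot overlap with the C3 π* orbital. Turning a ketone hemiketal into an ester makes the shift irreversible, and the absence of base keeps C4–H (α to C3) from enolising and the β-silyloxy group from eliminating.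

Step 13
Reactants: 19 (3S,4R)-3-(ArCH2)-4-[(R)-Ar(TBSO)methyl]-3-hydroxydihydrofuran-2(3H)-one
Product: 20 (3S,4R)-3-(ArCH2)-4-[(R)-Ar(hydroxy)methyl]-3-hydroxydihydrofuran-2(3H)-one
Conditions: HF·pyridine, THF, 0 °C → rt
Reagents that add atoms: none
Why: Fluoride cleavage of the remaining silyl ether in an acidic medium avoids a free C7 alkoxide, which could otherwise attack C2 and translactonise.

Step 14
Reactants: 20 (3S,4R)-3-(ArCH2)-4-[(R)-Ar(hydroxy)methyl]-3-hydroxydihydrofuran-2(3H)-one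
Product: 21 (3S,4S)-4-[4-(benzyloxy)-3-methoxybenzoyl]-3-(ArCH2)-3-hydroxydihydrofuran-2(3H)-one
Conditions: Dess–Martin periodinane, CH2Cl2, 0 °C → rt
Reagents that add atoms: none
Why: Dess–Martin oxidation should convert the secondary benzylic C7 alcohol into the aryl ketone under neutral conditions, the tertiary C3 alcohol cannot be oxidised, and the newly acidic C4–H meets no base.

Step 15
Reactants: 21 (3S,4S)-4-[4-(benzyloxy)-3-methoxybenzoyl]-3-(ArCH2)-3-hydroxydihydrofuran-2(3H)-one
Product: 22 (3S,4S)-3-hydroxy-4-(4-hydroxy-3-methoxybenzoyl)-3-(4-hydroxy-3-methoxybenzyl)dihydrofuran-2(3H)-one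
Conditions: H2 (1 atm), 10% Pd/C, EtOAc, rt
Reagents that add atoms: none
Why: Catalytic hydrogenolysis of the two aryl benzyl ethers should be much faster than reduction of the electron-rich, para-oxygenated aryl ketone, and the neutral medium preserves C3 and C4.

**Compound list**

1 | methyl 3-hydroxypropanoate | COC(=O)CCO | starting material
2 | methyl 3-[(tert-butyldimethylsilyl)oxy]propanoate | COC(=O)CCO[Si](C)(C)C(C)(C)C | intermediate
3 | 3-[(tert-butyldimethylsilyl)oxy]propanoic acid | OC(=O)CCO[Si](C)(C)C(C)(C)C | intermediate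
4 | (R)-4-benzyl-2-oxazolidinone | O=C1N[C@H](Cc2ccccc2)CO1 | starting material
5 | 3-[(tert-butyldimethylsilyl)oxy]propanoic pivalic anhydride | CC(C)(C)C(=O)OC(=O)CCO[Si](C)(C)C(C)(C)C | intermediate (not isolated)
6 | (R)-4-benzyl-3-{3-[(tert-butyldimethylsilyl)oxy]propanoyl}oxazolidin-2-one | O=C1OC[C@@H](Cc2ccccc2)N1C(=O)CCO[Si](C)(C)C(C)(C)C | intermediate
7 | O-benzylvanillin (4-benzyloxy-3-methoxybenzaldehyde) | COc1cc(C=O)ccc1OCc1ccccc1 | starting material
8 | (R)-4-benzyl-3-[(2R,3R)-3-[4-(benzyloxy)-3-methoxyphenyl]-2-{[(tert-butyldimethylsilyl)oxy]methyl}-3-hydroxypropanoyl]oxazolidin-2-one | O=C1OC[C@@H](Cc2ccccc2)N1C(=O)[C@H](CO[Si](C)(C)C(C)(C)C)[C@@H](O)c1ccc(OCc2ccccc2)c(OC)c1 | intermediate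
9 | (2R,3R)-3-[4-(benzyloxy)-3-methoxyphenyl]-2-{[(tert-butyldimethylsilyl)oxy]methyl}-3-hydroxy-N-methoxy-N-methylpropanamide | CON(C)C(=O)[C@H](CO[Si](C)(C)C(C)(C)C)[C@@H](O)c1ccc(OCc2ccccc2)c(OC)c1 | intermediate
10 | (2R,3R)-3-[4-(benzyloxy)-3-methoxyphenyl]-3-[(tert-butyldimethylsilyl)oxy]-2-{[(tert-butyldimethylsilyl)oxy]methyl}-N-methoxy-N-methylpropanamide | CON(C)C(=O)[C@H](CO[Si](C)(C)C(C)(C)C)[C@@H](O[Si](C)(C)C(C)(C)C)c1ccc(OCc2ccccc2)c(OC)c1 | intermediate
11 | (2R,3R)-3-[4-(benzyloxy)-3-methoxyphenyl]-3-[(tert-butyldimethylsilyl)oxy]-2-{[(tert-butyldimethylsilyl)oxy]methyl}propanal | O=C[C@H](CO[Si](C)(C)C(C)(C)C)[C@@H](O[Si](C)(C)C(C)(C)C)c1ccc(OCc2ccccc2)c(OC)c1 | intermediate (not isolated)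
12 | (3R,4R)-4-[4-(benzyloxy)-3-methoxyphenyl]-4-[(tert-butyldimethylsilyl)oxy]-3-{[(tert-butyldimethylsilyl)oxy]methyl}but-1-yne | C#C[C@H](CO[Si](C)(C)C(C)(C)C)[C@@H](O[Si](C)(C)C(C)(C)C)c1ccc(OCc2ccccc2)c(OC)c1 | intermediate
13 | 4-(benzyloxy)-3-methoxybenzyl alcohol | COc1cc(CO)ccc1OCc1ccccc1 | starting material
14 | 4-(benzyloxy)-3-methoxybenzyl chloride | COc1cc(CCl)ccc1OCc1ccccc1 | intermediate
15 | (4R,5R)-1,5-bis[4-(benzyloxy)-3-methoxyphenyl]-5-[(tert-butyldimethylsilyl)oxy]-4-{[(tert-butyldimethylsilyl)oxy]methyl}pent-2-yne | COc1cc(CC#C[C@H](CO[Si](C)(C)C(C)(C)C)[C@@H](O[Si](C)(C)C(C)(C)C)c2ccc(OCc3ccccc3)c(OC)c2)ccc1OCc1ccccc1 | intermediate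
16 | (4R,5R)-1,5-bis[4-(benzyloxy)-3-methoxyphenyl]-5-[(tert-butyldimethylsilyl)oxy]-4-{[(tert-butyldimethylsilyl)oxy]methyl}pentane-2,3-dione | COc1cc(CC(=O)C(=O)[C@H](CO[Si](C)(C)C(C)(C)C)[C@@H](O[Si](C)(C)C(C)(C)C)c2ccc(OCc3ccccc3)c(OC)c2)ccc1OCc1ccccc1 | intermediate
17 | (4R,5R)-1,5-bis[4-(benzyloxy)-3-methoxyphenyl]-5-[(tert-butyldimethylsilyl)oxy]-4-(hydroxymethyl)pentane-2,3-dione (key-step precursor) | COc1cc(CC(=O)C(=O)[C@H](CO)[C@@H](O[Si](C)(C)C(C)(C)C)c2ccc(OCc3ccccc3)c(OC)c2)ccc1OCc1ccccc1 | intermediate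
18 | (2R,4R)-2-[4-(benzyloxy)-3-methoxybenzyl]-4-{(R)-[4-(benzyloxy)-3-methoxyphenyl][(tert-butyldimethylsilyl)oxy]methyl}-2-hydroxydihydrofuran-3(2H)-one (reactive C2 epimer shown; it interconverts with its C2 epimer through 17) | COc1cc(C[C@@]2(O)OC[C@H]([C@@H](O[Si](C)(C)C(C)(C)C)c3ccc(OCc4ccccc4)c(OC)c3)C2=O)ccc1OCc1ccccc1 | intermediate (not isolated)
19 | (3S,4R)-3-[4-(benzyloxy)-3-methoxybenzyl]-4-{(R)-[4-(benzyloxy)-3-methoxyphenyl][(tert-butyldimethylsilyl)oxy]methyl}-3-hydroxydihydrofuran-2(3H)-one (key-step product) | COc1cc(C[C@@]2(O)C(=O)OC[C@@H]2[C@@H](O[Si](C)(C)C(C)(C)C)c2ccc(OCc3ccccc3)c(OC)c2)ccc1OCc1ccccc1 | intermediate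
20 | (3S,4R)-3-[4-(benzyloxy)-3-methoxybenzyl]-4-{(R)-[4-(benzyloxy)-3-methoxyphenyl](hydroxy)methyl}-3-hydroxydihydrofuran-2(3H)-one | COc1cc(C[C@@]2(O)C(=O)OC[C@@H]2[C@@H](O)c2ccc(OCc3ccccc3)c(OC)c2)ccc1OCc1ccccc1 | intermediate
21 | (3S,4S)-4-[4-(benzyloxy)-3-methoxybenzoyl]-3-[4-(benzyloxy)-3-methoxybenzyl]-3-hydroxydihydrofuran-2(3H)-one | COc1cc(C[C@@]2(O)C(=O)OC[C@@H]2C(=O)c2ccc(OCc3ccccc3)c(OC)c2)ccc1OCc1ccccc1 | intermediate
22 | (3S,4S)-3-hydroxy-4-(4-hydroxy-3-methoxybenzoyl)-3-(4-hydroxy-3-methoxybenzyl)dihydrofuran-2(3H)-one (CNP0321349.1) | COc1cc(C[C@@]2(O)C(=O)OC[C@@H]2C(=O)c2ccc(O)c(OC)c2)ccc1O | target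

**Step count and risks**

Total step count: 15 (14 in the main line plus the one-step preparation of chloride 14).
Longest linear sequence: 14 steps (steps 1–7 and 9–15, from compound 1).

Steps most likely to fail:

1. Step 12. The benzyl group may migrate across the wrong ring face (C3 epimer). C4 may enolise, or the C7 silyloxy group may eliminate, before the shift. The hemiketal may lose water to an exocyclic enol ether, or the Lewis acid may ionise the benzylic silyl ether. The fallback builds C3 by enolate chemistry on a preformed lactone; it sets out from alkyne 12 and returns at lactone 19. Anti-Markovnikov hydroboration of 12 with dicyclohexylborane and oxidation with NaBO3·4H2O should give the aldehyde (3R,4R)-4-Ar-4-(TBSO)-3-(TBSOCH2)butanal F1. HF·pyridine/pyridine at 0 °C should free the primary hydroxyl, which closes to the lactol 4-[(R)-Ar(TBSO)methyl]tetrahydrofuran-2-ol F2. Oxidation with TEMPO (cat.) and PhI(OAc)2 should give the γ-lactone 4-[(R)-Ar(TBSO)methyl]dihydrofuran-2(3H)-one F3. Its lithium enolate (LiN(SiMe3)2, THF, −78 °C) should be hydroxylated by 2-(phenylsulfonyl)-3-phenyloxaziridine to the α-hydroxy lactone F4 (C3 epimers, both usable). TESOTf/2,6-lutidine should give the α-triethylsilyloxy lactone F5. Deprotonation with LiN(i-Pr)2 and alkylation with chloride 14 (NaI, DMPU, −78 °C) is expected to occur anti to the bulky C4 side chain, giving the 3-benzylated 3-triethylsilyloxy lactone F6 with benzyl trans and oxygen cis to that chain. Brief treatment with HF·pyridine should remove the triethylsilyl ether in the presence of the hindered benzylic TBS ether and deliver 19.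

2. Step 10. The enolisable benzyl dione may be cleaved through its enol, or permanganate may attack the doubly activated ArCH2 methylene or the alkoxyarene rings. The fallback reaches the dione by stepwise oxygenation of an alkene; it sets out from alkyne 15 and returns at dione 16. Semi-hydrogenation (H2, Pd/CaCO3 poisoned with Pb(OAc)2, quinoline, EtOAc) should give the (2Z,4R,5R)-1,5-bis(Ar)-5-(TBSO)-4-(TBSOCH2)pent-2-ene F7. OsO4 (cat.) with N-methylmorpholine N-oxide in acetone/H2O should give the syn-2,3-diol F8 (two diastereomers that converge). Oxidation of both carbinols with IBX in DMSO at rt, which needs no base and does not cleave the C–C bond, should give 16.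

3. Step 7. The aldehyde may epimerise at C4 or lose silanolate by β-elimination under carbonate/methanol, or may be released incompletely from the aluminium hemiaminal. The fallback uses a non-basic olefination followed by carbenoid rearrangement (Corey–Fuchs); it sets out from Weinreb amide 10 and returns at alkyne 12. Reduction of 10 with i-Bu2AlH at −78 °C and isolation gives aldehyde 11. CBr4, PPh3 and Zn in CH2Cl2 at 0 °C should give the (3R,4R)-4-Ar-1,1-dibromo-4-(TBSO)-3-(TBSOCH2)but-1-ene F9. n-BuLi (2.2 equiv) in THF at −78 °C, then aqueous NH4Cl, should give 12.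

Further compounds
F1 | step 12 | (3R,4R)-4-[4-(benzyloxy)-3-methoxyphenyl]-4-[(tert-butyldimethylsilyl)oxy]-3-{[(tert-butyldimethylsilyl)oxy]methyl}butanal | O=CC[C@H](CO[Si](C)(C)C(C)(C)C)[C@@H](O[Si](C)(C)C(C)(C)C)c1ccc(OCc2ccccc2)c(OC)c1
F2 | step 12 | 4-{(R)-[4-(benzyloxy)-3-methoxyphenyl][(tert-butyldimethylsilyl)oxy]methyl}tetrahydrofuran-2-ol (C4 as in 12; anomers) | OC1C[C@@H]([C@@H](O[Si](C)(C)C(C)(C)C)c2ccc(OCc3ccccc3)c(OC)c2)CO1
F3 | step 12 | 4-{(R)-[4-(benzyloxy)-3-methoxyphenyl][(tert-butyldimethylsilyl)oxy]methyl}dihydrofuran-2(3H)-one (C4 as in 12) | O=C1C[C@@H]([C@@H](O[Si](C)(C)C(C)(C)C)c2ccc(OCc3ccccc3)c(OC)c2)CO1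
F4 | step 12 | 4-{(R)-[4-(benzyloxy)-3-methoxyphenyl][(tert-butyldimethylsilyl)oxy]methyl}-3-hydroxydihydrofuran-2(3H)-one (C4 as in 12; C3 epimers) | O=C1OC[C@H]([C@@H](O[Si](C)(C)C(C)(C)C)c2ccc(OCc3ccccc3)c(OC)c2)C1O
F5 | step 12 | 4-{(R)-[4-(benzyloxy)-3-methoxyphenyl][(tert-butyldimethylsilyl)oxy]methyl}-3-[(triethylsilyl)oxy]dihydrofuran-2(3H)-one (C4 as in 12; C3 epimers) | O=C1OC[C@H]([C@@H](O[Si](C)(C)C(C)(C)C)c2ccc(OCc3ccccc3)c(OC)c2)C1O[Si](CC)(CC)CC
F6 | step 12 | (3S,4R)-3-[4-(benzyloxy)-3-methoxybenzyl]-4-{(R)-[4-(benzyloxy)-3-methoxyphenyl][(tert-butyldimethylsilyl)oxy]methyl}-3-[(triethylsilyl)oxy]dihydrofuran-2(3H)-one | COc1cc(C[C@@]2(O[Si](CC)(CC)CC)C(=O)OC[C@@H]2[C@@H](O[Si](C)(C)C(C)(C)C)c2ccc(OCc3ccccc3)c(OC)c2)ccc1OCc1ccccc1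
F7 | step 10 | (2Z,4R,5R)-1,5-bis[4-(benzyloxy)-3-methoxyphenyl]-5-[(tert-butyldimethylsilyl)oxy]-4-{[(tert-butyldimethylsilyl)oxy]methyl}pent-2-ene | COc1cc(C/C=C\[C@H](CO[Si](C)(C)C(C)(C)C)[C@@H](O[Si](C)(C)C(C)(C)C)c2ccc(OCc3ccccc3)c(OC)c2)ccc1OCc1ccccc1
F8 | step 10 | 1,5-bis[4-(benzyloxy)-3-methoxyphenyl]-5-[(tert-butyldimethylsilyl)oxy]-4-{[(tert-butyldimethylsilyl)oxy]methyl}pentane-2,3-diol (syn-diol, two diastereomers; C4 and C5 as in 15) | COc1cc(CC(O)C(O)[C@H](CO[Si](C)(C)C(C)(C)C)[C@@H](O[Si](C)(C)C(C)(C)C)c2ccc(OCc3ccccc3)c(OC)c2)ccc1OCc1ccccc1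
F9 | step 7 | (3R,4R)-4-[4-(benzyloxy)-3-methoxyphenyl]-1,1-dibromo-4-[(tert-butyldimethylsilyl)oxy]-3-{[(tert-butyldimethylsilyl)oxy]methyl}but-1-ene | BrC(Br)=C[C@H](CO[Si](C)(C)C(C)(C)C)[C@@H](O[Si](C)(C)C(C)(C)C)c1ccc(OCc2ccccc2)c(OC)c1
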